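## Retrosynthetic overview
1. Cut both central-ring–CH2 bonds (the two positions ortho to the ring OH) in one operation. The ring carbons become C–Br electrophiles. Each CH2 comes from the C=O carbon of 4-hydroxybenzaldehyde, used with inverted polarity as its N–H hydrazone (a benzyl-carbanion equivalent that loses N2 tracelessly).
2. The ring dibromide comes from OH-directed ortho,ortho'-dibromination of the parent bibenzyl phenol.
3. The bibenzyl phenol comes from an sp3–sp2 cut at the central ring: 3-vinylanisole (hydroboration) plus 3-bromo-5-methoxyphenol (B-alkyl Suzuki coupling).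
4. No ring is formed, since all four benzene rings are bought, and no protecting groups are used.

Assumption: the SMILES has no stereocentre and no stereogenic double bond, so the target is achiral and no stereocontrol is needed.

## Route

Step 1
Reactants: 1 3-vinylanisole (1-ethenyl-3-methoxybenzene); 2 3-bromo-5-methoxyphenol
Product: 4 3-methoxy-5-[2-(3-methoxyphenyl)ethyl]phenol, via alkylborane 3 (not isolated)
Conditions: 9-BBN (1.1 equiv), THF, 0 °C → rt; then 2, PdCl2(dppf) (3 mol %), 3 M aq NaOH, THF, 65 °C; aq NH4Cl work-up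
Reagents that add atoms: 9-borabicyclo[3.3.1]nonane (9-BBN), B1C2CCCC1CCC2 (boryl group present in 3 only)
Why: 9-BBN adds anti-Markovnikov to the styrene and the B-alkyl-9-BBN then undergoes a B-alkyl Suzuki–Miyaura coupling with the aryl bromide, while the phenol travels as its sodium phenoxide (meta to C–Br, so oxidative addition is not slowed); no stereocentre is formed.

Step 2
Reactants: 4 3-methoxy-5-[2-(3-methoxyphenyl)ethyl]phenol
Product: 5 2,6-dibromo-3-methoxy-5-[2-(3-methoxyphenyl)ethyl]phenol
Conditions: NBS (2.05 equiv, slow addition), i-Pr2NH (20 mol %), CH2Cl2, −40 → 0 °C, dark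
Reagents that add atoms: N-bromosuccinimide, O=C1CCC(=O)N1Br
Why: This is an amine-catalysed ortho-bromination of a phenol (electrophilic aromatic substitution), in which i-Pr2NBr formed from NBS hydrogen-bonds to the OH and delivers Br+ to the two ortho carbons (phenol itself gives 2,6-dibromophenol with the para position untouched), and the anisole ring is too unreactive to compete at or below 0 °C; no stereocentre is formed.

Step 3 (key step)
Reactants: 5 2,6-dibromo-3-methoxy-5-[2-(3-methoxyphenyl)ethyl]phenol; 6 4-hydroxybenzaldehyde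
Product: 8 2,6-bis[(4-hydroxyphenyl)methyl]-3-methoxy-5-[2-(3-methoxyphenyl)ethyl]phenol (target), via hydrazone 7 (not isolated)
Conditions: 6 (3 equiv), N2H4·H2O (3.3 equiv), THF, rt, then volatiles removed; 5, Ni(cod)2 (20 mol %), PMe3 (40 mol %), LiOt-Bu (8 equiv, terminal base), DBU (1 equiv, proton shuttle, unchanged), THF/1,4-dioxane, 90 °C, Ar; aq NH4Cl to pH 5
Reagents that add atoms: hydrazine monohydrate, NN.O (both N atoms present in 7 only)
Why: Proposed new method: the normally electrophilic aldehyde carbon of 6 becomes nucleophilic as its N–H hydrazone 7 (aza-enamine, benzyl-carbanion equivalent) and is joined to the electrophilic C–Br carbons of 5, because Ni(0)/PMe3 inserts into each C–Br bond, the deprotonated hydrazone binds through N and shifts to its C-bound form, C–C reductive elimination gives ArCH(Ar')N=NH, and base-induced loss of N2 (Wolff–Kishner type) leaves the CH2 link; the closest known reaction type is the Ni-catalysed cross-coupling of aryl bromides with aldehyde N–H hydrazones (umpolung carbonyl coupling, which tolerates the water of hydrazine hydrate), extended here to a twofold coupling at di-ortho-substituted positions with all phenols carried as lithium phenoxides, which is defensible because PMe3 is a very small ligand, O–Li is the smallest possible ortho neighbour and can act as internal base for the Ni-bound hydrazone, neither C–Br has an ortho hydrogen (no aryne), and unprotected 2,6-dibromophenols are proven cross-coupling partners; no stereocentre is formed.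

## Compound list
1 | 1-ethenyl-3-methoxybenzene (3-vinylanisole) | C=Cc1cccc(OC)c1 | starting material
2 | 3-bromo-5-methoxyphenol | COc1cc(O)cc(Br)c1 | starting material
3 | 9-[2-(3-methoxyphenyl)ethyl]-9-borabicyclo[3.3.1]nonane (not isolated) | COc1cccc(CCB2C3CCCC2CCC3)c1 | intermediate
4 | 3-methoxy-5-[2-(3-methoxyphenyl)ethyl]phenol | COc1cccc(CCc2cc(O)cc(OC)c2)c1 | intermediate
5 | 2,6-dibromo-3-methoxy-5-[2-(3-methoxyphenyl)ethyl]phenol | COc1cccc(CCc2cc(OC)c(Br)c(O)c2Br)c1 | intermediate
6 | 4-hydroxybenzaldehyde | O=Cc1ccc(O)cc1 | starting material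
7 | 4-[(E)-hydrazinylidenemethyl]phenol (not isolated) | N/N=C/c1ccc(O)cc1 | intermediate
8 | 2,6-bis[(4-hydroxyphenyl)methyl]-3-methoxy-5-[2-(3-methoxyphenyl)ethyl]phenol (achiral) | COc1cccc(CCc2cc(OC)c(Cc3ccc(O)cc3)c(O)c2Cc2ccc(O)cc2)c1 | target

## Summary
Total step count: 3
Longest linear sequence: 3 steps (1/2 → 4 → 5 → 8)

## Steps most likely to fail, with fallbacks

**Step 3.** The likely losses in this twofold hindered coupling are hydrodebromination of 5 and plain Wolff–Kishner reduction of 7. The fallback sets out from 5 and comes back at 8. It replaces the catalytic hydrazone carbanion with a preformed benzylzinc reagent and masks the phenols.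
- 5 is O-benzylated (BnBr, K2CO3, DMF) to 2-(benzyloxy)-1,3-dibromo-4-methoxy-6-[2-(3-methoxyphenyl)ethyl]benzene F1.
- Commercial 4-(benzyloxy)benzyl chloride is converted with Zn dust/LiCl in THF into [4-(benzyloxy)benzyl]zinc chloride F2.
- A twofold Negishi coupling (Pd-PEPPSI-IPent or Pd(OAc)2/SPhos, THF, 50 °C) is a reaction type proven for di-ortho-substituted aryl bromides. It gives 2-(benzyloxy)-1,3-bis[4-(benzyloxy)benzyl]-4-methoxy-6-[2-(3-methoxyphenyl)ethyl]benzene F3.
- Hydrogenolysis (H2, Pd/C, EtOAc/MeOH) removes the three benzyl groups and gives 8.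

**Step 2.** The risk is bromination para to the OH, or tribromination, because all three free positions of the ring are activated. The fallback sets out from 4 and comes back at 8. It drops halogenation and swaps the roles of the two coupling partners.
- The strictly ortho-specific magnesium-phenoxide formylation (MgCl2, Et3N, paraformaldehyde, MeCN, reflux) first gives 2-hydroxy-4-methoxy-6-[2-(3-methoxyphenyl)ethyl]benzaldehyde F4.
- Resubmitting F4 to the same conditions gives 2-hydroxy-4-methoxy-6-[2-(3-methoxyphenyl)ethyl]benzene-1,3-dicarbaldehyde F5.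
- N2H4·H2O in THF converts F5 into 2,6-bis[(E)-hydrazinylidenemethyl]-3-methoxy-5-[2-(3-methoxyphenyl)ethyl]phenol F6.
- F6 serves as a double benzyl-carbanion equivalent. It is coupled with the unhindered, cheap 4-bromophenol (2.5 equiv) under the Ni(cod)2/PMe3/LiOt-Bu conditions of step 3 to give 8.

**Step 1.** The risks are protodeboronation and slow coupling of the bromophenoxide. The fallback sets out from 1 and 2 and comes back at 4. A Heck reaction (Pd(OAc)2, P(o-tol)3, Et3N, DMF, 100 °C) gives 3-methoxy-5-[(E)-2-(3-methoxyphenyl)ethenyl]phenol F7. Hydrogenation (H2, Pd/C, EtOAc, rt) then gives 4.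

## Further compounds
F1 | step 3 | 2-(benzyloxy)-1,3-dibromo-4-methoxy-6-[2-(3-methoxyphenyl)ethyl]benzene | COc1cccc(CCc2cc(OC)c(Br)c(OCc3ccccc3)c2Br)c1
F2 | step 3 | [4-(benzyloxy)benzyl]zinc chloride | Cl[Zn]Cc1ccc(OCc2ccccc2)cc1
F3 | step 3 | 2-(benzyloxy)-1,3-bis[4-(benzyloxy)benzyl]-4-methoxy-6-[2-(3-methoxyphenyl)ethyl]benzene | COc1cccc(CCc2cc(OC)c(Cc3ccc(OCc4ccccc4)cc3)c(OCc3ccccc3)c2Cc2ccc(OCc3ccccc3)cc2)c1
F4 | step 2 | 2-hydroxy-4-methoxy-6-[2-(3-methoxyphenyl)ethyl]benzaldehyde | COc1cccc(CCc2cc(OC)cc(O)c2C=O)c1
F5 | step 2 | 2-hydroxy-4-methoxy-6-[2-(3-methoxyphenyl)ethyl]benzene-1,3-dicarbaldehyde | COc1cccc(CCc2cc(OC)c(C=O)c(O)c2C=O)c1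
F6 | step 2 | 2,6-bis[(E)-hydrazinylidenemethyl]-3-methoxy-5-[2-(3-methoxyphenyl)ethyl]phenol | COc1cccc(CCc2cc(OC)c(/C=N/N)c(O)c2/C=N/N)c1
F7 | step 1 | 3-methoxy-5-[(E)-2-(3-methoxyphenyl)ethenyl]phenol | COc1cccc(/C=C/c2cc(O)cc(OC)c2)c1
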